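## Retrosynthetic overview

1. Feature: the target is a bicyclo[3.2.1]octan-8-one (six-membered ring C1–C2–C3–C4–C5–C8, five-membered ring C1–C7–C6–C5–C8). The aryl/methyl bridge C6–C7 joins the allyl bridgehead C1 to C5, the methoxylated neighbour of the C8 carbonyl, so shifting C6 from C5 back to C8 gives a cyclobutanol cis-fused to the six-membered ring.
2. Last disconnection (C5–C6): oxidation of a C4=C5 methyl enol ether beside the C8 cyclobutanol sends C6 from C8 to C5 (semipinacol ring expansion) and sets C4–OH, C5–OMe and the C8 ketone together.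
3. Key disconnection (C1–C7 and C8–C6): [2+2] photocycloaddition of (S)-3-allyl-2-silyloxy-5-methoxycyclohex-2-enone with (E)-isoelemicin builds the cyclobutane and four stereocentres under control of the C3 methoxy group.
4. The enone is made from 4-methoxycyclohexanone (α-allylation, α'-hydroxylation, oxidation to the diosphenol, O-silylation, chiral-phase resolution); the methoxy group stays γ to the carbonyl, and so base-stable, until the diosphenol stage. Isoelemicin comes from a Suzuki–Miyaura coupling.
5. Ring order: six-membered ring (purchased), cyclobutane (step 7), five-membered ring by ring expansion (step 10).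

Key step: step 7

Remark: the target atom labels C1–C8 (C1 allyl bridgehead, C2 CH2, C3 OMe, C4 OH, C5 OMe bridgehead, C6 aryl, C7 methyl, C8 ketone) are kept for all intermediates, and stereodescriptors refer to these labels.

## Route

Step 1
Reactants: 1 4-methoxycyclohexanone; 2 allyl bromide
Product: 4 2-allyl-4-methoxycyclohexan-1-one as a racemic cis/trans mixture, via lithium enolate 3 (not isolated)
Conditions: LiN(iPr)2, THF, −78 °C; then 2, DMPU, −78 → 0 °C
Reagents that add atoms: none
Why: Enolate C-alkylation with a reactive allylic halide; the γ-methoxy group is inert to base, and the stereoisomer mixture is immaterial because the new centre (C1) becomes sp2 in step 3.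

Step 2
Reactants: 4 2-allyl-4-methoxycyclohexan-1-one
Product: 6 2-allyl-6-hydroxy-4-methoxycyclohexan-1-one as a diastereomer mixture, via potassium enolate 5 (not isolated)
Conditions: KN(SiMe3)2, THF, −78 °C; then 2-(phenylsulfonyl)-3-phenyloxaziridine, −78 °C; aq. NH4Cl
Reagents that add atoms: 2-(phenylsulfonyl)-3-phenyloxaziridine, O=S(=O)(c1ccccc1)N1OC1c1ccccc1
Why: The hindered amide base should deprotonate the unsubstituted α-methylene (C5) under kinetic control, and the enolate is oxidised by the N-sulfonyloxaziridine (enolate α-hydroxylation); the configuration of the new carbinol is irrelevant because it is oxidised in step 3.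

Step 3
Reactants: 6 2-allyl-6-hydroxy-4-methoxycyclohexan-1-one
Product: 8 rac-3-allyl-2-hydroxy-5-methoxycyclohex-2-en-1-one, via 1,2-dione 7 (not isolated)
Conditions: Dess–Martin periodinane, CH2Cl2, 0 °C → rt; SiO2
Reagents that add atoms: none
Why: Dess–Martin oxidation of the acyloin gives the 1,2-dione, which should enolise towards the allyl-bearing carbon to the more substituted conjugated diosphenol, so that C1 and C5 cease to be stereocentres and only C3 (racemic) remains.

Step 4
Reactants: 8 rac-3-allyl-2-hydroxy-5-methoxycyclohex-2-en-1-one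
Product: 9 rac-3-allyl-2-(tert-butyldimethylsilyloxy)-5-methoxycyclohex-2-en-1-one
Conditions: TBSCl, imidazole, DMF, 0 °C → rt
Reagents that add atoms: tert-butyldimethylsilyl chloride, CC(C)(C)[Si](C)(C)Cl
Why: O-Silylation of the acidic enol hydroxyl under imidazole conditions, which are mild enough that the now β-disposed methoxy group should not be eliminated.

Step 5
Reactants: 9 rac-3-allyl-2-(tert-butyldimethylsilyloxy)-5-methoxycyclohex-2-en-1-one
Product: 10 (S)-3-allyl-2-(tert-butyldimethylsilyloxy)-5-methoxycyclohex-2-en-1-one
Conditions: preparative HPLC, immobilised amylose tris(3,5-dimethylphenylcarbamate) phase, n-hexane/iPrOH, rt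
Reagents that add atoms: none
Why: Direct chromatographic resolution on a chiral phase; 9 has one configurationally stable stereocentre (C3) and an enone chromophore, and the (S) assignment would be confirmed crystallographically on a later intermediate.

Step 6
Reactants: 11 5-bromo-1,2,3-trimethoxybenzene; 12 (E)-prop-1-enylboronic acid pinacol ester
Product: 13 (E)-isoelemicin, 1,2,3-trimethoxy-5-[(E)-prop-1-enyl]benzene
Conditions: Pd(PPh3)4 (3 mol %), K2CO3, dioxane/H2O, 90 °C
Reagents that add atoms: none
Why: Suzuki–Miyaura coupling should transfer the propenyl group to the aryl bromide with retention of the E geometry.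

Step 7
Reactants: 10 (S)-3-allyl-2-(tert-butyldimethylsilyloxy)-5-methoxycyclohex-2-en-1-one; 13 (E)-isoelemicin
Product: 14 (1R,3S,6S,7R,8R) cis-fused bicyclo[4.2.0]octan-2-one photoadduct: six-membered ring C1–C2–C3–C4–C5(=O)–C8, cyclobutane C1–C7–C6–C8, allyl on C1, OMe on C3, OSi(tBu)Me2 on C8, aryl on C6 exo, methyl on C7 endo
Conditions: hν (366 nm LED), 13 (5 equiv), degassed CH2Cl2, −40 °C
Reagents that add atoms: none
Why: Irradiation into the n→π* band of 10, where 13 is transparent, and intersystem crossing give the triplet enone, whose β-carbon C1 bonds to the methyl-bearing alkene carbon C7 to give the best-stabilised triplet 1,4-biradical (C8 radical flanked by carbonyl and silyloxy oxygen, C6 benzylic), and after spin inversion C8–C6 radical recombination closes the cyclobutane. The closest known reaction type is the intermolecular enone–alkene [2+2] photocycloaddition of cyclohexenones, including 2-acyloxy and 2-silyloxy enones, with arylalkenes. The one new ring, the four-membered ring C1–C7–C6–C8, is closed stepwise by 1,4-biradical collapse in the cis-fused mode on the six-membered ring, the fusion most readily reached when the planar C8 radical closes onto a chain already anchored at C1. C1 is set by attack on the enone face opposite the C3 methoxy group (a pseudoaxial methoxy shields its own face of C1, a pseudoequatorial one leaves axial anti attack), C8 by the cis closure, and C7/C6 by the biradical, which can rotate before closing and should place methyl and aryl trans with the large aryl group on the convex face. The step needs head-to-head regiochemistry, anti facial selectivity and the aryl-exo/methyl-endo arrangement; the first rests on the captodative/benzylic biradical, the second on the C3 stereocentre, and the third on reversibility of the first bond, since biradicals that could only close with the aryl group under the six-membered ring should fragment back to 10 and 13.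

Step 8
Reactants: 14 photoadduct
Product: 16 (1R,3S,6S,7R,8R) C4=C5 methyl enol ether of 14 (5-methoxybicyclo[4.2.0]oct-4-ene in target labels and otherwise as 14), via potassium enolate 15 (not isolated)
Conditions: KN(SiMe3)2, THF/DMPU, −78 °C; then MeOTf, −78 °C
Reagents that add atoms: methyl trifluoromethanesulfonate, COS(=O)(=O)C(F)(F)F
Why: Only C4 carries α-hydrogens (C8 is quaternary), so the enolate is regiodefined, and a hard methylating agent on a dissociated potassium enolate in a dipolar medium should favour O-alkylation (enolate O-methylation) at a temperature where loss of the C3 methoxy group is slow; no stereocentre is formed.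

Step 9
Reactants: 16 silyl-protected methyl enol ether
Product: 17 (1R,3S,6S,7R,8R) cyclobutanol: 16 with free C8–OH
Conditions: Bu4NF, THF, 0 °C → rt
Reagents that add atoms: none
Why: Fluoride-mediated desilylation frees the tertiary alcohol under non-acidic conditions that should spare the acid-labile enol ether and the cyclobutanol.

Step 10
Reactants: 17 cyclobutanol methyl enol ether
Product: 19 (1R,3S,4S,5S,6S,7R)-1-allyl-4-hydroxy-3,5-dimethoxy-7-methyl-6-(3,4,5-trimethoxyphenyl)bicyclo[3.2.1]octan-8-one (target labels), via epoxy alcohol 18 (not isolated)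
Conditions: VO(acac)2 (5 mol %), t-BuOOH (1.2 equiv, decane), CH2Cl2, 0 °C
Reagents that add atoms: tert-butyl hydroperoxide, CC(C)(C)OO
Why: The tertiary allylic C8 hydroxyl binds the vanadium peroxide and delivers oxygen to the C4=C5 enol ether on its own face (hydroxyl-directed epoxidation), which sets C4; the α-methoxy epoxide then opens at C5 to the oxocarbenium ion and the exocyclic, antiperiplanar C8–C6 cyclobutane bond migrates to C5 with retention at C6 while C8 becomes the ketone (strain-driven semipinacol ring expansion), which sets C5.

## Compound list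

1 | 4-methoxycyclohexanone | COC1CCC(=O)CC1 | starting material
2 | allyl bromide | C=CCBr | starting material
3 | lithium 4-methoxycyclohex-1-en-1-olate (racemic) | [Li+].[O-]C1=CCC(OC)CC1 | intermediate
4 | 2-allyl-4-methoxycyclohexan-1-one (racemic, cis/trans mixture, no defined stereocentre) | C=CCC1CC(OC)CCC1=O | intermediate
5 | potassium 6-allyl-4-methoxycyclohex-1-en-1-olate (stereoisomer mixture) | C=CCC1CC(OC)CC=C1[O-].[K+] | intermediate
6 | 2-allyl-6-hydroxy-4-methoxycyclohexan-1-one (racemic diastereomer mixture) | C=CCC1CC(OC)CC(O)C1=O | intermediate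
7 | 3-allyl-5-methoxycyclohexane-1,2-dione (racemic diastereomer mixture) | C=CCC1CC(OC)CC(=O)C1=O | intermediate
8 | rac-3-allyl-2-hydroxy-5-methoxycyclohex-2-en-1-one | C=CCC1=C(O)C(=O)CC(OC)C1 | intermediate
9 | rac-3-allyl-2-(tert-butyldimethylsilyloxy)-5-methoxycyclohex-2-en-1-one | C=CCC1=C(O[Si](C)(C)C(C)(C)C)C(=O)CC(OC)C1 | intermediate
10 | (S)-3-allyl-2-(tert-butyldimethylsilyloxy)-5-methoxycyclohex-2-en-1-one | C=CCC1=C(O[Si](C)(C)C(C)(C)C)C(=O)C[C@@H](OC)C1 | intermediate
11 | 5-bromo-1,2,3-trimethoxybenzene | COc1cc(Br)cc(OC)c1OC | starting material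
12 | 4,4,5,5-tetramethyl-2-[(E)-prop-1-enyl]-1,3,2-dioxaborolane | C/C=C/B1OC(C)(C)C(C)(C)O1 | starting material
13 | (E)-isoelemicin | C/C=C/c1cc(OC)c(OC)c(OC)c1 | intermediate
14 | photoadduct, (1R,3S,6S,7R,8R) in target labels: cis-fused 1-allyl-8-(tert-butyldimethylsilyloxy)-3-methoxy-7-methyl-6-(3,4,5-trimethoxyphenyl)bicyclo[4.2.0]octan-5-one, cyclobutane anti to C3–OMe, aryl exo, methyl endo | C=CC[C@]12C[C@H](OC)CC(=O)[C@@]1(O[Si](C)(C)C(C)(C)C)[C@H](c3cc(OC)c(OC)c(OC)c3)[C@H]2C | intermediate
15 | potassium C4=C5 enolate of 14 | C=CC[C@]12C[C@H](OC)C=C([O-])[C@@]1(O[Si](C)(C)C(C)(C)C)[C@H](c3cc(OC)c(OC)c(OC)c3)[C@H]2C.[K+] | intermediate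
16 | C4=C5 methyl enol ether of 14, (1R,3S,6S,7R,8R) | C=CC[C@]12C[C@H](OC)C=C(OC)[C@@]1(O[Si](C)(C)C(C)(C)C)[C@H](c3cc(OC)c(OC)c(OC)c3)[C@H]2C | intermediate
17 | cyclobutanol methyl enol ether (16 with C8–OH), (1R,3S,6S,7R,8R) | C=CC[C@]12C[C@H](OC)C=C(OC)[C@@]1(O)[C@H](c3cc(OC)c(OC)c(OC)c3)[C@H]2C | intermediate
18 | C4–C5 epoxide of 17, epoxide oxygen on the face of the C8 hydroxyl | C=CC[C@]12C[C@H](OC)[C@@H]4O[C@]4(OC)[C@@]1(O)[C@H](c3cc(OC)c(OC)c(OC)c3)[C@H]2C | intermediate
19 | CNP0275320.2, (1R,3S,4S,5S,6S,7R)-1-allyl-4-hydroxy-3,5-dimethoxy-7-methyl-6-(3,4,5-trimethoxyphenyl)bicyclo[3.2.1]octan-8-one (target labels) | C=CC[C@]12C[C@H](OC)[C@H](O)[C@](OC)(C1=O)[C@H](c1cc(OC)c(OC)c(OC)c1)[C@H]2C | target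

## Step count and risk

Total step count: 10. Longest linear sequence: 9 (steps 1–5 and 7–10).

Steps most likely to fail:

1. Step 7. Triplet energy transfer from the excited enone to the styrene (E/Z isomerisation and styrene dimerisation) may outrun cycloaddition, the small C3 methoxy group may discriminate the enone faces poorly, and closure may occur with the aryl group on the concave face. Fallback, setting out from 10 and returning at 14: 10 would be irradiated under the same conditions with alkenylboronate 12 in place of 13. Compound 12 has a high triplet energy and should not quench the enone, and the α-boryl radical at C6 should lead to the same head-to-head adduct with the bulky boryl group exo and methyl endo, the cyclobutylboronate F1. Treatment of F1 with KHF2 (MeOH/H2O) would give the potassium trifluoroborate F2. The aryl group would then be installed by nickel/photoredox cross-coupling of F2 with bromide 11 (NiCl2(dme), 4,4'-di-tert-butyl-2,2'-bipyridine, [Ir(dF(CF3)ppy)2(bpy)]PF6, 2,6-lutidine, dioxane, blue LED), the C6 radical being captured on the convex face, to give 14.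

2. Step 10. Oxygen may be delivered to the wrong face, the enol ether may be protonated so that ring expansion occurs without oxygen transfer, or the ring bond C8–C1 may migrate in place of C8–C6. Fallback, setting out from 17 and returning at 19, separating oxygenation from rearrangement: hydrogen-bond-directed dihydroxylation of 17 (OsO4, TMEDA, CH2Cl2, −78 °C; aq. NaHSO3) on the face of the C8 hydroxyl, with collapse of the C5 hemiketal, would give the dihydroxy ketone F4. Selective silylation of the secondary C4 hydroxyl (Et3SiCl, imidazole) would give silyl ether F5. Lewis-acid-promoted α-ketol rearrangement (BF3·OEt2, CH2Cl2, −40 °C), again driven by cyclobutane strain, would move C6 from C8 to the C5 carbonyl carbon and give the tertiary alcohol F6. Methylation of the C5 hydroxyl (MeOTf, 2,6-di-tert-butyl-4-methylpyridine, CH2Cl2) would give methyl ether F7, and desilylation (Bu4NF, THF) would give 19.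

3. Step 8. C-Methylation at C4 may compete with O-methylation, and the enolate may expel the C3 methoxy group (E1cB). Fallback, setting out from 14 and returning at 16 without a strong base: ketalisation of 14 (MeOSiMe3, cat. Me3SiOTf, CH2Cl2, −78 °C) would give the dimethyl ketal F3. Elimination of methanol from F3 with Me3SiOTf/iPr2NEt (CH2Cl2, −20 °C) can only occur towards C4, the sole neighbour bearing hydrogen, and would give 16.

Further compounds
F1 | step 7 | cyclobutylboronate, as 14 with a pinacolboryl group in place of the aryl group on C6 (exo), methyl on C7 endo | C=CC[C@]12C[C@H](OC)CC(=O)[C@@]1(O[Si](C)(C)C(C)(C)C)[C@H](B3OC(C)(C)C(C)(C)O3)[C@H]2C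
F2 | step 7 | potassium trifluoroborate derived from F1 | C=CC[C@]12C[C@H](OC)CC(=O)[C@@]1(O[Si](C)(C)C(C)(C)C)[C@H]([B-](F)(F)F)[C@H]2C.[K+]
F3 | step 8 | C5 dimethyl ketal of 14 | C=CC[C@]12C[C@H](OC)CC(OC)(OC)[C@@]1(O[Si](C)(C)C(C)(C)C)[C@H](c3cc(OC)c(OC)c(OC)c3)[C@H]2C
F4 | step 10 | 4,8-dihydroxy-5-ketone, C4–OH on the face of C8–OH, bicyclo[4.2.0] skeleton of 14 | C=CC[C@]12C[C@H](OC)[C@H](O)C(=O)[C@@]1(O)[C@H](c3cc(OC)c(OC)c(OC)c3)[C@H]2C
F5 | step 10 | C4 triethylsilyl ether of F4 | C=CC[C@]12C[C@H](OC)[C@H](O[Si](CC)(CC)CC)C(=O)[C@@]1(O)[C@H](c3cc(OC)c(OC)c(OC)c3)[C@H]2C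
F6 | step 10 | ring-expanded 5-hydroxybicyclo[3.2.1]octan-8-one with C4–OSiEt3, configuration as in 19 | C=CC[C@]12C[C@H](OC)[C@H](O[Si](CC)(CC)CC)[C@](O)(C1=O)[C@H](c3cc(OC)c(OC)c(OC)c3)[C@H]2C
F7 | step 10 | C5 methyl ether of F6 (19 as its C4 triethylsilyl ether) | C=CC[C@]12C[C@H](OC)[C@H](O[Si](CC)(CC)CC)[C@](OC)(C1=O)[C@H](c3cc(OC)c(OC)c(OC)c3)[C@H]2C
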